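(The data were generated by integration with constants of no real substance.)

If substrate and other conformer leave their common pool at one shared rate, should this flask be timed in minutes or in turnovers?

| flask | substrate | other conformer | remark | time |
|---|---|---|---|---|
| amber | 1.4 M | 1 M | run made earlier |  |
| green | 2.2 M | 1 M | run made earlier |  |
| flask | 1.0 M | 1.00 M |  | 10 min |

- amber (time / min: isomer of the product / %, target / %): 1.50: 3.1, 5.4; 3.00: 6.7, 11.7; 5.00: 11.4, 17.1; 6.00: 12.4, 20.2
- green (time / min: isomer of the product / %, target / %): 0.500: 0.4, 2.6; 1.00: 2.2, 4.5; 2.50: 4.6, 10.0; 6.00: 11.6, 20.7

(readings scatter by 0.5 percentage points)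

- ratio of isomer of the product to target at 10 s
- ratio of isomer of the product to target at 80 s
- ratio of isomer of the product to target at 10 min

- the earlier runs were read with a standard deviation of 0.5 percentage points

What do the runs show first? The pool is the substrate plus the other conformer, and the products are target and isomer of the product. At 6.00 min the amber run has made 32.6% of products and the green run 32.3%, although their charges differ.

What rate follows? Treating the pool's loss as apparent first-order, the mean of these two totals gives a rate constant k of 0.0654 min⁻¹.

Is a single time enough? No, so I test it on amber at 3.00 min, which gives 0.0678 min⁻¹.

What do you carry forward? The turnover count N, the product of k and elapsed time. For the flask at 10 min it is 0.654, so the pool should keep a fraction exp(−N), or 52.0% of the charge. The weak spot is that the flask's equal charges lie outside both runs, so this k is an extrapolation.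

And the ratio r of isomer of the product to target? The runs stop at a count of 0.392, which is less than the flask's count, so no reading covers the last asked time. At 6.00 min r reads 0.614 in amber and 0.560 in green. I take their mean, 0.587, as my estimate for the flask at 10 min, knowing that it is read at a smaller count.

The forecast gave 0.97 at 10 s, 0.83 at 80 s and 0.62 at 10 min, the last from relaxation “toward a conformer fraction of about 0.365, a ratio of about 0.58”. My estimate of 0.587 for 10 min lies below the forecast's 0.62.

The flask gives 0.884 at 10 s, 0.695 at 80 s and 0.824 at 10 min.

    substrate ⇌ other conformer (K = 0.380, k = 0.248 min⁻¹)
    substrate → target (k = 0.0674 min⁻¹)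
    target ⇌ isomer of the product (K = 2.27, k = 0.0714 min⁻¹)
    other conformer → isomer of the product (k = 0.0630 min⁻¹)

At 10.0 min the flask's pool holds 51.6% of the charge, against the 52.0% counted. The neighbour charged with 1.7 M of substrate holds 51.6% at that time, against the same 52.0% counted, with r at 0.801. In the flask, target is made 4.65 times faster than it is used up at 4.39 min, each step taken net. By 10.0 min that factor has fallen to 2.09, and r stands at 0.824, higher than the forecast's 0.62.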